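## The problem

The target 13 is a drimane: a trans-fused decalin (ring A = C1–C5 and C10, ring B = C5–C10) with a gem-dimethyl group on C4 and an angular methyl on the quaternary C10. Ring B is functionalised at every carbon except the two ring-fusion atoms: an allylic (2E,4E,6E)-octatrienoate on C6, the C7=C8 alkene with its methyl on C8, and a fully substituted C9 carrying a tertiary hydroxyl and the C11 aldehyde. Four stereocentres must be set (C5, C6, C9, C10), and C10 is the one that can control the rest. Once its methyl is β, it and the 4β-methyl close the β face of ring B, so protonation at C5, hydride addition at C6 and oxidation at C9 all come from the α face. That is right for C5 (5α-H) and C9 (9α-OH) but wrong for C6 (it gives 6β-OH), so the 6α-ester must be formed with inversion. The fragile groups are the tertiary α-hydroxy aldehyde (base-induced α-ketol shift), the allylic ester (ionisation, elimination towards C5) and above all the trienoate, which survives neither osmylation nor hydrogenation nor strong nucleophiles and must go on last. The enabling feature is the pattern of ring B: oxygen on C6 and C9 para to each other, the alkene between them with a methyl on C8, and a methyl on C10. This is 2,6-dimethyl-1,4-benzoquinone 1 with its C10=C5 bond free to act as dienophile, and C1–C4 with the gem-dimethyl end is the diene 2.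

## Retrosynthesis

**C6–O acyl bond (13 ⇒ 11 + 12).** The ester is cut first because the triene cannot pass through any of the oxidations or reductions the core needs. The cut is made with inversion at C6, since every hydride reduction of a C6 ketone in this ring system delivers the 6β-alcohol. The precursor 11 already holds all core stereocentres (C6 as the epimer) and the purchased acid 12. The forward reaction must be an SN2 esterification at a shielded secondary allylic carbinol that leaves the tertiary hydroxyl and the aldehyde alone.

**Oxidation level at C11 and the O6 mask (11 ⇒ 10 ⇒ 9).** No skeletal bond is cut here. The aldehyde is traced to the primary alcohol of diol 9, and O6 is carried as a silyl ether so that C11–OH is the only oxidisable hydroxyl at that point. The forward steps need a non-acidic oxidation that does not cleave the glycol, and a desilylation that avoids base.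

**C9–O and C11–O (9 ⇒ 8).** Both oxygens are removed together to give the exocyclic alkene of diene 8. The neighbouring cut, C9–C11 (adding a one-carbon nucleophile to a C9 ketone), is rejected: the nucleophile would enter from the open α face and leave the hydroxyl β, the wrong epimer. Osmylation from the same α face puts oxygen α and leaves C11 β, as required. The forward reaction must choose the 1,1-disubstituted alkene over the C7=C8 alkene.

**C9=C11 (8 ⇒ 7).** This is the only carbon–carbon bond not made in the key step. It is cut by a carbonyl methylenation, which leads back to the 11-nor enone 7, whose C9 carbonyl has no α-hydrogen.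

**Ring A saturation, O6 silylation, C6 reduction (7 ⇒ 6 ⇒ 5 ⇒ 4).** The C2=C3 alkene is a relic of the cycloaddition. It is removed after the enedione has been reduced to a hydroxy-enone and before the exocyclic methylene exists; only in that window is it the single unhindered, unconjugated alkene in the molecule. The C6 alcohol of 5 comes from the enedione 4 by 1,2-reduction at the carbonyl that is not flanked by the quaternary carbon.

**C5 configuration (4 ⇒ 3).** The trans ring fusion is traced to the cis-fused adduct 3 by epimerisation. C5 is α to the C6 carbonyl and is the only enolisable position, so the correction costs one step.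

**C1–C10 and C4–C5 (3 ⇒ 1 + 2).** Cutting these two bonds opens ring A and gives two purchased compounds. The alternative of building ring B onto a ring A piece would mean installing both oxygens, the alkene and the C8 methyl afterwards; here they are all in the quinone. The forward reaction must form a quaternary centre with absolute control, orient the diene so that its CH2 end bonds to the methyl-bearing carbon, and overcome the reluctance of a diene with a Z-methyl group.

## Roads not taken

**Alternative 1: radical bicyclisation of an epoxy-polyene.** The cut is C4–C5 and C9–C10 of the acyclic epoxide A2. In the forward step Cp2TiCl (trivalent titanium, made from Cp2TiCl2 and manganese) opens the epoxide to the tertiary C4 radical, which closes rings A and B in succession and ends as the exocyclic alkene of A1.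
- Merits: the trans ring fusion and C5, C9 and C10 all follow from one epoxide stereocentre, with no equilibration at C5. C11 is already on C9 with the right configuration. In these respects it is better than the chosen plan, which needs an epimerisation and three steps to install C11.
- Weak points for 13: A1 carries oxygen where the target has none (C3, to be removed) and none where the target needs it. C6 is an unactivated methylene, C9 a methine, and the alkene is exocyclic at C8 rather than C7=C8. Isomerisation, C9 hydroxylation and a selective C6 oxidation with α configuration would all follow, the last with no obvious control.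
- Comparison: the chosen plan sets against the cleaner ring fusion of Alternative 1 the fact that ring B leaves its key step with both oxygens, the alkene and the C8 methyl in place and nothing to delete.

**Alternative 2: lactone Ireland–Claisen contraction.** The cut is C9–C10, made by a [3,3] shift that also breaks C6–O of the six-membered allylic lactone A4. Enolisation and silylation (KN(SiMe3)2, TBSCl) give the ketene acetal, which rearranges to the dienoic acid A3.
- Merits: the bond between two fully substituted carbons is made intramolecularly, and C9 arrives oxygenated with C11 at the acid level. The 5,7-diene of A3 could in principle take α-face hydroboration at C5=C6 to give 5α-H and 6α-OH directly. That would avoid the inversion the chosen plan needs, and on this point the alternative is better on paper.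
- Weak points: the two-atom C7=C8 tether between C9 and C6 allows only a boat transition state. A model of that boat places C11 anti to the C10 methyl across the new bond, which would put the carboxyl on the α face of C9; the configuration drawn for A3 therefore cannot be taken for granted. The silyl dienolate is a 2H-pyran and could open electrocyclically instead of rearranging. Enantioenriched A4 needs its own multistep preparation, and hydroboration of a conjugated diene is not reliably site-selective.
- Comparison: the chosen plan offers purchased starting materials, one catalytic asymmetric step and a C9 configuration fixed by a simple facial argument.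

**Alternative 3: silyloxydiene Diels–Alder forming ring B.** The cut is C7–C8 and C9–C10. The silyloxydiene A6 and (E)-but-2-enal A7 combine under the same type of chiral boron catalyst to give the silyl enol ether A5.
- Merits: all fifteen carbons, including C11 and C12, are assembled in one convergent step, and C6 is already oxygenated. In carbon count per step it beats the chosen plan.
- Weak points: the diene terminus C10 is fully substituted, and the diene is twisted out of plane by the gem-dimethyl group and the C10 methyl. The dienophile is a β-substituted enal, so the quaternary centre must form between two unreactive partners. In A5 the formyl group lies anti to the C10 methyl, the alkene C7=C8 is missing and C9 is a methine, so a dehydrogenation and an enolate hydroxylation are still needed. The route also ends with the same C6 ketone reduction and inversion as the chosen plan.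
- Comparison: the chosen cycloaddition uses a far more reactive dienophile (a quinone), lets the hindered diene terminus bond second, and delivers ring B at the correct oxidation pattern.

Key step: step 1

Convention: drimane numbering throughout (C11 on C9, C12 = methyl on C8, C13/C14 on C4, C15 on C10); β is the face of the C10 methyl; "11-nor" means C11 is not yet present.

Assumption: the (R)-configured catalyst is specified because the accepted pre-transition-state model for quinones (boron on the carbonyl lone pair syn to C–H, reacting double bond stacked on an aryl group) predicts the 10β-methyl adduct; both antipodes are sold as solutions, and the other would be used if the sense proved opposite.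

## Route

Step 1
Reactants: 1 2,6-dimethyl-1,4-benzoquinone; 2 4-methylpenta-1,3-diene
Product: 3 cis-fused 11-nordrima-2,7-diene-6,9-dione (5β-H; 10β-CH3) [(4aR,8aS)-2,5,5,8a-tetramethyl-4a,5,8,8a-tetrahydronaphthalene-1,4-dione]
Conditions: (R)-3,3-diphenyl-1-(o-tolyl)tetrahydro-1H,3H-pyrrolo[1,2-c][1,3,2]oxazaborole (20 mol%), HNTf2 (18 mol%), 2 (4 equiv), CH2Cl2, −78 → −20 °C
Reagents that add atoms: none
Why: The protonated oxazaborolidine, a chiral boron Lewis acid, binds the one carbonyl of 1 that is flanked by C–H (future C6) on the lone pair syn to that C–H, and a vinylic C–H···O contact to the ring oxygen holds the adjacent C=C over an aryl group of the catalyst. Activation through this carbonyl makes the methyl-bearing β-carbon (future C10) the electrophilic end; the unsubstituted CH2 terminus of 2, with the larger HOMO coefficient and no steric load, bonds there first (C1–C10) and the dimethyl terminus closes onto the α-carbon (C4–C5) in a concerted, asynchronous, suprafacial [4+2] cycloaddition. The closest known reaction type is the cationic oxazaborolidine-catalysed enantioselective Diels–Alder reaction of substituted 1,4-benzoquinones with simple dienes, including trisubstituted quinone double bonds that give an angular methyl. Ring A is closed as a cyclohexene by intermolecular [4+2] annulation, both new bonds forming in the one step. C10 is set by the catalyst, whose aryl group covers one face of the bound double bond; C5 follows from C10 because addition to the dienophile is suprafacial, hence the cis fusion (neither diene terminus becomes stereogenic, so endo or exo orientation has no stereochemical consequence). The two C=C bonds of 1 are homotopic, so site and face selection are a single question answered by the catalyst, while regiochemistry is secured by the substrate, since only one carbonyl can bind and only one orientation pairs the nucleophilic with the electrophilic terminus. What the step needs most is rate, because 2 must reach its s-cis form against its Z-methyl group; hence the excess of diene and the triflimide form of the catalyst.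

Step 2
Reactants: 3 cis-fused 11-nordrima-2,7-diene-6,9-dione
Product: 4 trans-fused 11-nordrima-2,7-diene-6,9-dione (5α-H) [(4aS,8aS)-2,5,5,8a-tetramethyl-4a,5,8,8a-tetrahydronaphthalene-1,4-dione]
Conditions: DBU (0.2 equiv), CH2Cl2, 23 °C
Reagents that add atoms: none
Why: Base-mediated epimerisation through the C5=C6 dienolate; C5–H is the only enolisable α-hydrogen because C10 is quaternary. Reprotonation from the α face, anti to the C10 methyl, and the lower strain of the trans-fused enedione should carry 3 over to 4, as in the classical cis-to-trans equilibration of quinone Diels–Alder adducts.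

Step 3
Reactants: 4 trans-fused 11-nordrima-2,7-diene-6,9-dione
Product: 5 6β-hydroxy-11-nordrima-2,7-dien-9-one
Conditions: NaBH4, CeCl3·7H2O, MeOH, −78 °C
Reagents that add atoms: none
Why: Luche 1,2-reduction; the C9 carbonyl is flanked by the quaternary C10 and the methyl-bearing C8, whereas C6 has only hydrogen-bearing neighbours, so hydride should go to C6. The 4β- and 10β-methyl groups are syn-axial over the β face of C6, so hydride enters from the α face and the new hydroxyl is β.

Step 4
Reactants: 5 6β-hydroxy-11-nordrima-2,7-dien-9-one
Product: 6 6β-(triethylsilyloxy)-11-nordrima-2,7-dien-9-one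
Conditions: TESOTf, 2,6-lutidine, CH2Cl2, −78 → 0 °C
Reagents that add atoms: triethylsilyl trifluoromethanesulfonate CC[Si](CC)(CC)OS(=O)(=O)C(F)(F)F
Why: Silyl triflate with a hindered pyridine base silylates even strongly shielded secondary alcohols. The triethylsilyl ether survives ylide base, osmylation and activated-DMSO oxidation and can later be removed with buffered fluoride.

Step 5
Reactants: 6 6β-(triethylsilyloxy)-11-nordrima-2,7-dien-9-one
Product: 7 6β-(triethylsilyloxy)-11-nordrim-7-en-9-one
Conditions: H2 (1 atm), RhCl(PPh3)3 (5 mol%), toluene–EtOH (1:1), 23 °C
Reagents that add atoms: none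
Why: Homogeneous hydrogenation with RhCl(PPh3)3 reduces the cis-disubstituted, unconjugated C2=C3 alkene and leaves the trisubstituted, conjugated C7=C8 alkene. No stereocentre is formed; the step sits here because later the exocyclic methylene would compete.

Step 6
Reactants: 7 6β-(triethylsilyloxy)-11-nordrim-7-en-9-one
Product: 8 6β-(triethylsilyloxy)drima-7,9(11)-diene
Conditions: Ph3PCH3Br, KOtBu, toluene, 90 °C
Reagents that add atoms: methyltriphenylphosphonium bromide C[P+](c1ccccc1)(c1ccccc1)c1ccccc1.[Br-]
Why: Wittig methylenation with the ylide generated by KOtBu in hot toluene, the usual protocol for hindered ketones. The C9 carbonyl has no α-hydrogen, and the γ-hydrogen on C6 is pseudo-equatorial and poorly aligned for deprotonation.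

Step 7
Reactants: 8 6β-(triethylsilyloxy)drima-7,9(11)-diene
Product: 9 6β-(triethylsilyloxy)drim-7-ene-9α,11-diol
Conditions: OsO4 (5 mol%), NMO, acetone–H2O (8:1), 23 °C
Reagents that add atoms: osmium tetroxide O=[Os](=O)(=O)=O; N-methylmorpholine N-oxide C[N+]1([O-])CCOCC1
Why: Catalytic (Upjohn) dihydroxylation; the 1,1-disubstituted exocyclic alkene should react in preference to the trisubstituted C7=C8 alkene, which is shielded and inductively deactivated by the allylic 6β-silyloxy group. Osmium adds from the α face, anti to the axial C10 methyl, giving the 9α-hydroxyl with C11 β, as known for dihydroxylation of drima-7,9(11)-dienes.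

Step 8
Reactants: 9 6β-(triethylsilyloxy)drim-7-ene-9α,11-diol
Product: 10 9α-hydroxy-6β-(triethylsilyloxy)drim-7-en-11-al
Conditions: SO3·pyridine, DMSO, iPr2NEt, CH2Cl2, 0 °C
Reagents that add atoms: none
Why: Parikh–Doering oxidation of the only oxidisable hydroxyl; the tertiary C9 hydroxyl cannot react. Activated-DMSO oxidants do not cleave the glycol, and the non-acidic medium spares the allylic silyl ether.

Step 9
Reactants: 10 9α-hydroxy-6β-(triethylsilyloxy)drim-7-en-11-al
Product: 11 6β,9α-dihydroxydrim-7-en-11-al
Conditions: HF·pyridine, pyridine, THF, 0 → 23 °C
Reagents that add atoms: none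
Why: Fluoride-driven Si–O cleavage under buffered, non-basic conditions. This avoids the α-ketol rearrangement that base could trigger in the tertiary α-hydroxy aldehyde and the ionisation that strong acid could cause at the allylic C6.

Step 10
Reactants: 11 6β,9α-dihydroxydrim-7-en-11-al; 12 (2E,4E,6E)-octa-2,4,6-trienoic acid
Product: 13 9α-hydroxy-11-oxodrim-7-en-6α-yl (2E,4E,6E)-octa-2,4,6-trienoate
Conditions: PPh3, DIAD, toluene, 0 → 23 °C
Reagents that add atoms: none
Why: Mitsunobu esterification; the 6β-hydroxyl is converted into an alkoxyphosphonium ion and displaced by the carboxylate of 12 from the open α face (SN2), which inverts C6 to the 6α-ester. The tertiary hydroxyl is inert under these conditions, and ionisation to an allyl cation is disfavoured by the electron-poor C9 next to C8.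

## Compound list

1 | 2,6-dimethyl-1,4-benzoquinone | CC1=CC(=O)C=C(C)C1=O | starting material
2 | 4-methylpenta-1,3-diene | C=CC=C(C)C | starting material
3 | cis-fused 11-nordrima-2,7-diene-6,9-dione (5β-H, 10β-CH3) | O=C1C=C(C)C(=O)[C@@]2(C)CC=CC(C)(C)[C@@H]12 | intermediate
4 | trans-fused 11-nordrima-2,7-diene-6,9-dione (5α-H) | O=C1C=C(C)C(=O)[C@@]2(C)CC=CC(C)(C)[C@H]12 | intermediate
5 | 6β-hydroxy-11-nordrima-2,7-dien-9-one | O[C@@H]1C=C(C)C(=O)[C@@]2(C)CC=CC(C)(C)[C@H]12 | intermediate
6 | 6β-(triethylsilyloxy)-11-nordrima-2,7-dien-9-one | CC[Si](CC)(CC)O[C@@H]1C=C(C)C(=O)[C@@]2(C)CC=CC(C)(C)[C@H]12 | intermediate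
7 | 6β-(triethylsilyloxy)-11-nordrim-7-en-9-one | CC[Si](CC)(CC)O[C@@H]1C=C(C)C(=O)[C@@]2(C)CCCC(C)(C)[C@H]12 | intermediate
8 | 6β-(triethylsilyloxy)drima-7,9(11)-diene | CC[Si](CC)(CC)O[C@@H]1C=C(C)C(=C)[C@@]2(C)CCCC(C)(C)[C@H]12 | intermediate
9 | 6β-(triethylsilyloxy)drim-7-ene-9α,11-diol | CC[Si](CC)(CC)O[C@@H]1C=C(C)[C@](O)(CO)[C@@]2(C)CCCC(C)(C)[C@H]12 | intermediate
10 | 9α-hydroxy-6β-(triethylsilyloxy)drim-7-en-11-al | CC[Si](CC)(CC)O[C@@H]1C=C(C)[C@](O)(C=O)[C@@]2(C)CCCC(C)(C)[C@H]12 | intermediate
11 | 6β,9α-dihydroxydrim-7-en-11-al | O[C@@H]1C=C(C)[C@](O)(C=O)[C@@]2(C)CCCC(C)(C)[C@H]12 | intermediate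
12 | (2E,4E,6E)-octa-2,4,6-trienoic acid | C/C=C/C=C/C=C/C(=O)O | starting material
13 | 9α-hydroxy-11-oxodrim-7-en-6α-yl (2E,4E,6E)-octa-2,4,6-trienoate | C/C=C/C=C/C=C/C(=O)O[C@H]1C=C(C)[C@](O)(C=O)[C@@]2(C)CCCC(C)(C)[C@H]12 | target

## Step count and risks

Total step count: 10. Longest linear sequence: 10 steps (1 and 2 to 13); 12 enters in the last step.

**Step 1 (key step).** The likely failure is a slow cycloaddition, because the Z-methyl of 2 disfavours the s-cis conformer. The strong acid catalyst could then oligomerise the diene, and any warming needed for conversion would erode enantioselectivity. The fallback uses a more nucleophilic diene with a removable C2 silyloxy group; it sets out from 1 and returns at 3.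
- 4-Methylpent-3-en-2-one F1 is silylated (TIPSOTf, Et3N, CH2Cl2, 0 °C) to 4-methyl-2-(triisopropylsilyloxy)penta-1,3-diene F2.
- With 1 and the same catalyst at −78 °C, F2 should form the same C1–C10 and C4–C5 bonds, probably stepwise by Mukaiyama–Michael addition and ring closure, to give the cis-fused 2-(triisopropylsilyloxy)-11-nordrima-2,7-diene-6,9-dione F3.
- CsF and PhNTf2 in DME exchange the silyl group for triflate, giving cis-fused 6,9-dioxo-11-nordrima-2,7-dien-2-yl trifluoromethanesulfonate F4.
- Formate reduction of the enol triflate (Pd(OAc)2, PPh3, Et3N, HCO2H, DMF, 60 °C) gives 3.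

**Step 10.** Formation of the alkoxyphosphonium ion at the doubly syn-axially shielded 6β-hydroxyl may be slow. The acid could then be activated instead, giving acylation with retention, or the activated alcohol could eliminate across C5–C6, where the 5α-hydrogen is antiperiplanar. The fallback inverts C6 early on a simple substrate and ends with an ordinary acylation; it sets out from 5 and returns at 13.
- 5 is inverted with 4-nitrobenzoic acid (PPh3, DIAD, toluene), the usual acid for hindered alcohols, to 9-oxo-11-nordrima-2,7-dien-6α-yl 4-nitrobenzoate F8.
- K2CO3 in MeOH releases 6α-hydroxy-11-nordrima-2,7-dien-9-one F9.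
- The operations of steps 4 to 9 are then repeated in the 6α series:
  - silylation to 6α-(triethylsilyloxy)-11-nordrima-2,7-dien-9-one F10;
  - hydrogenation to 6α-(triethylsilyloxy)-11-nordrim-7-en-9-one F11;
  - methylenation to 6α-(triethylsilyloxy)drima-7,9(11)-diene F12;
  - dihydroxylation to 6α-(triethylsilyloxy)drim-7-ene-9α,11-diol F13;
  - oxidation to 9α-hydroxy-6α-(triethylsilyloxy)drim-7-en-11-al F14;
  - desilylation to 6α,9α-dihydroxydrim-7-en-11-al F15.
- The exposed equatorial 6α-hydroxyl of F15 is acylated with 12 (EDC·HCl, DMAP, CH2Cl2) with retention to give 13.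

**Step 2.** The equilibrium may stop short of the trans isomer, since the angular methyl and the gem-dimethyl group reduce the usual preference for trans fusion. The fallback sets C5 kinetically; it sets out from 3 and returns at 4.
- α′-Deprotonation and silylation (KN(SiMe3)2, Me3SiCl, THF, −78 °C) give 6-(trimethylsilyloxy)-11-nordrima-2,5,7-trien-9-one F5.
- Protodesilylation at low temperature (Bu4NF, AcOH, THF, −78 °C) should protonate C5 from the α face, anti to the C10 methyl, to give 4.

**Step 3.** Hydride may also add at C9, or reduce both carbonyls. The fallback reduces both on purpose and oxidises one back; it sets out from 4 and returns at 5.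
- LiAlH4 in THF at 0 °C gives 11-nordrima-2,7-diene-6β,9β-diol F6 (the C9 configuration is immaterial).
- MnO2 in CH2Cl2 should oxidise only the C9 carbinol, whose pseudo-axial C–H is aligned with the alkene π system. The shielded pseudo-axial 6β-hydroxyl has its C–H in the alkene plane and should remain, giving 5.

**Step 6.** The bulky ylide may add slowly to the carbonyl next to the quaternary C10, leaving time for base-induced degradation of the γ-silyloxy enone. The fallback is a two-stage Peterson olefination with a smaller nucleophile; it sets out from 7 and returns at 8.
- Me3SiCH2Li with CeCl3 in THF at −78 °C adds from the α face to give 6β-(triethylsilyloxy)-9α-[(trimethylsilyl)methyl]-11-nordrim-7-en-9β-ol F7.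
- KH in THF induces syn elimination to 8.

## Further compounds

F1 | step 1 | 4-methylpent-3-en-2-one | CC(=O)C=C(C)C
F2 | step 1 | 4-methyl-2-(triisopropylsilyloxy)penta-1,3-diene | C=C(O[Si](C(C)C)(C(C)C)C(C)C)C=C(C)C
F3 | step 1 | cis-fused 2-(triisopropylsilyloxy)-11-nordrima-2,7-diene-6,9-dione (5β-H, 10β-CH3) | O=C1C=C(C)C(=O)[C@@]2(C)CC(O[Si](C(C)C)(C(C)C)C(C)C)=CC(C)(C)[C@@H]12
F4 | step 1 | cis-fused 6,9-dioxo-11-nordrima-2,7-dien-2-yl trifluoromethanesulfonate (5β-H, 10β-CH3) | O=C1C=C(C)C(=O)[C@@]2(C)CC(OS(=O)(=O)C(F)(F)F)=CC(C)(C)[C@@H]12
F5 | step 2 | 6-(trimethylsilyloxy)-11-nordrima-2,5,7-trien-9-one | C[Si](C)(C)OC1=C2C(C)(C)C=CC[C@]2(C)C(=O)C(C)=C1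
F6 | step 3 | 11-nordrima-2,7-diene-6β,9β-diol | O[C@@H]1C=C(C)[C@H](O)[C@@]2(C)CC=CC(C)(C)[C@H]12
F7 | step 6 | 6β-(triethylsilyloxy)-9α-[(trimethylsilyl)methyl]-11-nordrim-7-en-9β-ol | CC[Si](CC)(CC)O[C@@H]1C=C(C)[C@@](O)(C[Si](C)(C)C)[C@@]2(C)CCCC(C)(C)[C@H]12
F8 | step 10 | 9-oxo-11-nordrima-2,7-dien-6α-yl 4-nitrobenzoate | O=C(O[C@H]1C=C(C)C(=O)[C@@]2(C)CC=CC(C)(C)[C@H]12)c1ccc(cc1)[N+](=O)[O-]
F9 | step 10 | 6α-hydroxy-11-nordrima-2,7-dien-9-one | O[C@H]1C=C(C)C(=O)[C@@]2(C)CC=CC(C)(C)[C@H]12
F10 | step 10 | 6α-(triethylsilyloxy)-11-nordrima-2,7-dien-9-one | CC[Si](CC)(CC)O[C@H]1C=C(C)C(=O)[C@@]2(C)CC=CC(C)(C)[C@H]12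
F11 | step 10 | 6α-(triethylsilyloxy)-11-nordrim-7-en-9-one | CC[Si](CC)(CC)O[C@H]1C=C(C)C(=O)[C@@]2(C)CCCC(C)(C)[C@H]12
F12 | step 10 | 6α-(triethylsilyloxy)drima-7,9(11)-diene | CC[Si](CC)(CC)O[C@H]1C=C(C)C(=C)[C@@]2(C)CCCC(C)(C)[C@H]12
F13 | step 10 | 6α-(triethylsilyloxy)drim-7-ene-9α,11-diol | CC[Si](CC)(CC)O[C@H]1C=C(C)[C@](O)(CO)[C@@]2(C)CCCC(C)(C)[C@H]12
F14 | step 10 | 9α-hydroxy-6α-(triethylsilyloxy)drim-7-en-11-al | CC[Si](CC)(CC)O[C@H]1C=C(C)[C@](O)(C=O)[C@@]2(C)CCCC(C)(C)[C@H]12
F15 | step 10 | 6α,9α-dihydroxydrim-7-en-11-al | O[C@H]1C=C(C)[C@](O)(C=O)[C@@]2(C)CCCC(C)(C)[C@H]12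
A1 | alternative 1 | 3β-hydroxydrim-8(12)-en-11-yl acetate | C1CC(=C)[C@H](COC(C)=O)[C@@]2(C)CC[C@H](O)C(C)(C)[C@H]12
A2 | alternative 1 | (2E,6E,10S)-10,11-epoxy-3,7,11-trimethyldodeca-2,6-dien-1-yl acetate | CC(=O)OC/C=C(C)/CC/C=C(C)/CC[C@@H]1OC1(C)C
A3 | alternative 2 | 9α-(methoxymethoxy)drima-5,7-dien-11-oic acid | C1=C2C(C)(C)CCC[C@]2(C)[C@@](OCOC)(C(O)=O)C(C)=C1
A4 | alternative 2 | (6S)-3-(methoxymethoxy)-4-methyl-6-(2,6,6-trimethylcyclohex-1-en-1-yl)-3,6-dihydro-2H-pyran-2-one (either C3 epimer; C3 is lost on enolisation) | COCOC1C(C)=C[C@H](OC1=O)C1=C(C)CCCC1(C)C
A5 | alternative 3 | 6-(tert-butyldimethylsilyloxy)drim-5-en-11-al (endo adduct, 8β-CH3, formyl α) | CC(C)(C)[Si](C)(C)OC1=C2C(C)(C)CCC[C@]2(C)[C@H](C=O)[C@@H](C)C1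
A6 | alternative 3 | 1-[1-(tert-butyldimethylsilyloxy)ethenyl]-2,6,6-trimethylcyclohex-1-ene | C=C(O[Si](C)(C)C(C)(C)C)C1=C(C)CCCC1(C)C
A7 | alternative 3 | (E)-but-2-enal | C/C=C/C=O
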